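**Retrosynthetic overview**
- The last step is a global desilylation of the tris-TBS ether of the chalcone Ar–C(=O)–CH=CH–Ar'.
- Key disconnection: the C(=O)–CH(α) bond and, in the same operation, the C1'–C(=O) bond. Both come from a three-component carbonylative Heck coupling of 2,4-bis(TBSO)iodobenzene, CO and 4-(TBSO)-3,5-diprenylstyrene.
- Enabling feature: the carbonyl carbon is an isolated one-carbon unit between C1' of the resorcinol ring (ring A) and the α-CH of the E-CH=CH conjugated to the diprenylphenol ring (ring B), so it maps onto CO. The vinyl group is the only monosubstituted, ring-conjugated C=C beside two trisubstituted prenyl C=C.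
- Styrene: 4-hydroxybenzaldehyde, double ortho C-prenylation, TBS ether, Wittig methylenation. Iodide: 4-iodoresorcinol, bis-TBS ether.
- No ring is formed, since both benzene rings are bought intact. The only stereochemical element, the E alkene, is set in the key step.

Key step: step 5

Assumption: the target has no stereocentre and is achiral, so the stereochemical task reduces to the E geometry of the enone C=C; 4-iodoresorcinol is taken as commercially available.

**Step 1**
Reactants: 1 4-hydroxybenzaldehyde; 2 prenyl bromide (1-bromo-3-methylbut-2-ene, 2.5–3 equiv, added in portions)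
Product: 4 4-hydroxy-3,5-bis(3-methylbut-2-en-1-yl)benzaldehyde, via 4-hydroxy-3-prenylbenzaldehyde 3 (not isolated)
Conditions: KOH (10% aq., 3 equiv), 0 °C → rt
Reagents that add atoms: none
Why: This is a phenoxide C-alkylation in which water hydrogen-bonds the phenoxide oxygen, so SN2 attack on the primary carbon of 2 comes from the ring carbons ortho to oxygen (para is blocked by CHO), tautomerisation restores the phenol, and a second equivalent repeats the event at the other, equivalent ortho carbon.

**Step 2**
Reactants: 4 4-hydroxy-3,5-bis(3-methylbut-2-en-1-yl)benzaldehyde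
Product: 5 4-(tert-butyldimethylsilyloxy)-3,5-bis(3-methylbut-2-en-1-yl)benzaldehyde
Conditions: TBSCl, imidazole, DMAP (cat.), DMF, rt → 40 °C
Reagents that add atoms: tert-butyldimethylsilyl chloride, CC(C)(C)[Si](C)(C)Cl
Why: This is an imidazole-promoted silylation of a phenol, which the two flanking benzylic CH2 groups slow but do not prevent, while the aldehyde and the prenyl alkenes are inert.

**Step 3**
Reactants: 5 4-(tert-butyldimethylsilyloxy)-3,5-bis(3-methylbut-2-en-1-yl)benzaldehyde
Product: 6 tert-butyl[2,6-bis(3-methylbut-2-en-1-yl)-4-vinylphenoxy]dimethylsilane (4-TBSO-3,5-diprenylstyrene)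
Conditions: Ph3PCH3Br (1.3 equiv), KOtBu (1.2 equiv), THF, 0 °C → rt
Reagents that add atoms: methyltriphenylphosphonium bromide, C[P+](c1ccccc1)(c1ccccc1)c1ccccc1.[Br-]
Why: Wittig methylenation with the non-stabilised ylide turns ArCHO into ArCH=CH2, and the slight deficit of base relative to the phosphonium salt leaves no free alkoxide to attack the aryl silyl ether.

**Step 4**
Reactants: 7 4-iodoresorcinol (4-iodobenzene-1,3-diol)
Product: 8 1-iodo-2,4-bis(tert-butyldimethylsilyloxy)benzene
Conditions: TBSCl (2.4 equiv), imidazole, DMF, rt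
Reagents that add atoms: tert-butyldimethylsilyl chloride, CC(C)(C)[Si](C)(C)Cl
Why: This is a standard imidazole-promoted double silylation of two unhindered phenols, and the C–I bond is untouched.

**Step 5**
Reactants: 6 4-TBSO-3,5-diprenylstyrene; 8 1-iodo-2,4-bis(tert-butyldimethylsilyloxy)benzene (1.3 equiv); 9 carbon monoxide
Product: 11 (E)-1-[2,4-bis(tert-butyldimethylsilyloxy)phenyl]-3-[4-(tert-butyldimethylsilyloxy)-3,5-bis(3-methylbut-2-en-1-yl)phenyl]prop-2-en-1-one, via aroylpalladium(II) iodide 10 (not isolated)
Conditions: [(cinnamyl)PdCl]2 (2 mol %), BuPAd2 (cataCXium A, 8 mol %), NEt3 (2 equiv), CO (10 bar), BHT (trace), 1,4-dioxane, 100 °C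
Reagents that add atoms: none
Why: Pd(0) inserts into the C–I bond of 8, CO (9) inserts to give aroylpalladium(II) iodide 10, and 10 adds syn across the vinyl group of 6 with the acyl carbon bonding to the terminal CH2 and Pd going to the benzylic carbon (η3-benzyl stabilised); bond rotation, syn β-hydride elimination and capture of HI by NEt3 then release enone 11 and Pd(0). The closest known reaction type is the three-component palladium-catalysed carbonylative Heck reaction of aryl iodides, CO and styrenes, an established chalcone synthesis. No ring is closed and no stereocentre is created; the E geometry follows from the syn-elimination conformer that holds aroyl and aryl anti, and it is also the thermodynamic outcome. CO insertion must win over direct Heck arylation, which is secured by the CO pressure, the bulky electron-rich phosphine and the electron-rich, ortho-substituted aryl group that migrates quickly onto CO. Site selectivity among the three C=C bonds is secured by the substrate, because only the monosubstituted, ring-conjugated vinyl group binds and inserts readily, whereas the two trisubstituted prenyl alkenes are too hindered. Silylation of all three phenols and the use of a tertiary amine leave no O–H or N–H nucleophile that could intercept 10 or add to the new enone.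

**Step 6**
Reactants: 11 tris-TBS ether of abyssinone VI
Product: 12 abyssinone VI, (E)-1-(2,4-dihydroxyphenyl)-3-[4-hydroxy-3,5-bis(3-methylbut-2-en-1-yl)phenyl]prop-2-en-1-one
Conditions: TBAF (3.3 equiv), AcOH (3.3 equiv), THF, 0 °C
Reagents that add atoms: none
Why: Fluoride cleaves the aryl silyl ethers, driven by Si–F bond formation, and the acetic acid buffer protonates each phenoxide as it forms, so oxa-Michael addition of the 2'-oxygen is suppressed and the acid-sensitive o-prenylphenol units and the E alkene stay untouched.

**Compound list**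
1 | 4-hydroxybenzaldehyde | O=Cc1ccc(O)cc1 | starting material
2 | prenyl bromide (1-bromo-3-methylbut-2-ene) | CC(C)=CCBr | starting material
3 | 4-hydroxy-3-(3-methylbut-2-en-1-yl)benzaldehyde | CC(C)=CCc1cc(C=O)ccc1O | intermediate
4 | 4-hydroxy-3,5-bis(3-methylbut-2-en-1-yl)benzaldehyde | CC(C)=CCc1cc(C=O)cc(CC=C(C)C)c1O | intermediate
5 | 4-(tert-butyldimethylsilyloxy)-3,5-bis(3-methylbut-2-en-1-yl)benzaldehyde | CC(C)=CCc1cc(C=O)cc(CC=C(C)C)c1O[Si](C)(C)C(C)(C)C | intermediate
6 | tert-butyl[2,6-bis(3-methylbut-2-en-1-yl)-4-vinylphenoxy]dimethylsilane | CC(C)=CCc1cc(C=C)cc(CC=C(C)C)c1O[Si](C)(C)C(C)(C)C | intermediate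
7 | 4-iodoresorcinol | Oc1ccc(I)c(O)c1 | starting material
8 | 1-iodo-2,4-bis(tert-butyldimethylsilyloxy)benzene | CC(C)(C)[Si](C)(C)Oc1ccc(I)c(O[Si](C)(C)C(C)(C)C)c1 | intermediate
9 | carbon monoxide | [C-]#[O+] | starting material
10 | [2,4-bis(tert-butyldimethylsilyloxy)benzoyl]palladium(II) iodide (drawn without its phosphine ligand) | CC(C)(C)[Si](C)(C)Oc1ccc(C(=O)[Pd]I)c(O[Si](C)(C)C(C)(C)C)c1 | intermediate
11 | (E)-1-[2,4-bis(tert-butyldimethylsilyloxy)phenyl]-3-[4-(tert-butyldimethylsilyloxy)-3,5-bis(3-methylbut-2-en-1-yl)phenyl]prop-2-en-1-one | CC(C)=CCc1cc(/C=C/C(=O)c2ccc(O[Si](C)(C)C(C)(C)C)cc2O[Si](C)(C)C(C)(C)C)cc(CC=C(C)C)c1O[Si](C)(C)C(C)(C)C | intermediate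
12 | abyssinone VI | CC(C)=CCc1cc(/C=C/C(=O)c2ccc(O)cc2O)cc(CC=C(C)C)c1O | target

Total step count: 6
Longest linear sequence: 5 steps (1, 2, 3, 5, 6)

**Steps most likely to fail**

**Step 5.**
- Risks: direct arylation of the alkene before CO uptake, sluggish acylpalladation by the ortho-siloxy aroylpalladium species, thermal polymerisation of the electron-rich styrene, and Pd–H-mediated migration of the prenyl double bonds.
- The fallback sets out from 5 (with 8 and 9) and returns at 11.
- Bis(pinacolato)borylmethane is deprotonated with LiTMP (THF, 0 °C) to lithio-bis(pinacolboryl)methane F1. A boron-Wittig reaction of this anion with aldehyde 5 (−78 °C → rt) should give the (E)-styrylboronic pinacol ester F2.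
- Carbonylative Suzuki–Miyaura coupling of the boronate with 8 under CO 9 (PdCl2(dppf), K2CO3, anisole, 80 °C, 1 atm) again passes through 10. The same C(=O)–CH bond is now made by transmetalation and reductive elimination from a partner of preset E geometry, so no olefin insertion, no β-hydride elimination and no free styrene are involved.

**Step 1.**
- Risks: competition of O-alkylation with C-alkylation, stalling at the mono-alkylated stage, and hydrolysis of the allylic bromide in aqueous base.
- The fallback sets out from 1 (and 2) and returns at 6.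
- Bromination of 1 (Br2, AcOH, rt) fixes both ortho positions as 3,5-dibromo-4-hydroxybenzaldehyde F3.
- Wittig methylenation with an excess of ylide (the first equivalent is consumed by the phenol) gives 2,6-dibromo-4-vinylphenol F4. Silylation (TBSCl, imidazole, DMF) then gives tert-butyl(2,6-dibromo-4-vinylphenoxy)dimethylsilane F5.
- Zinc insertion into 2 (Zn dust, LiCl, THF) gives prenylzinc bromide F6.
- A double, linear-selective Negishi coupling of the dibromide with this zinc reagent (Pd(OAc)2, CPhos, THF, rt) places both prenyl groups at the halogen-defined carbons. At this temperature the vinyl group should not engage.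

**Step 6.**
- Risks: base-triggered oxa-Michael closure of the 2'-phenoxide onto the enone, or incomplete cleavage of the hindered ring-B silyl ether.
- The fallback sets out from 4 and 7 and returns at 12, using acetal protection that leaves without fluoride or base.
- 4 is converted with MOMCl/iPr2NEt (CH2Cl2, 0 °C → rt) into 4-(methoxymethoxy)-3,5-diprenylbenzaldehyde F7. Wittig methylenation as in step 3 gives 4-(methoxymethoxy)-3,5-diprenylstyrene F8.
- 7 gives with MOMCl/iPr2NEt 1-iodo-2,4-bis(methoxymethoxy)benzene F9.
- Carbonylative Heck coupling of the MOM styrene, the MOM iodide and 9 under the conditions of step 5 runs through [2,4-bis(methoxymethoxy)benzoyl]palladium(II) iodide F10 to the tris-MOM ether of abyssinone VI F11.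
- Transacetalisation (cat. HCl, MeOH, 40 °C) releases 12.

**Further compounds**
F1 | step 5 | lithio-bis(pinacolboryl)methane | [Li]C(B1OC(C)(C)C(C)(C)O1)B1OC(C)(C)C(C)(C)O1
F2 | step 5 | (E)-2-[4-(tert-butyldimethylsilyloxy)-3,5-diprenylstyryl]-4,4,5,5-tetramethyl-1,3,2-dioxaborolane | CC(C)=CCc1cc(/C=C/B2OC(C)(C)C(C)(C)O2)cc(CC=C(C)C)c1O[Si](C)(C)C(C)(C)C
F3 | step 1 | 3,5-dibromo-4-hydroxybenzaldehyde | O=Cc1cc(Br)c(O)c(Br)c1
F4 | step 1 | 2,6-dibromo-4-vinylphenol | C=Cc1cc(Br)c(O)c(Br)c1
F5 | step 1 | tert-butyl(2,6-dibromo-4-vinylphenoxy)dimethylsilane | C=Cc1cc(Br)c(O[Si](C)(C)C(C)(C)C)c(Br)c1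
F6 | step 1 | prenylzinc bromide | CC(C)=CC[Zn]Br
F7 | step 6 | 4-(methoxymethoxy)-3,5-bis(3-methylbut-2-en-1-yl)benzaldehyde | COCOc1c(CC=C(C)C)cc(C=O)cc1CC=C(C)C
F8 | step 6 | 2-(methoxymethoxy)-1,3-bis(3-methylbut-2-en-1-yl)-5-vinylbenzene | COCOc1c(CC=C(C)C)cc(C=C)cc1CC=C(C)C
F9 | step 6 | 1-iodo-2,4-bis(methoxymethoxy)benzene | COCOc1ccc(I)c(OCOC)c1
F10 | step 6 | [2,4-bis(methoxymethoxy)benzoyl]palladium(II) iodide (drawn without its phosphine ligand) | COCOc1ccc(C(=O)[Pd]I)c(OCOC)c1
F11 | step 6 | (E)-1-[2,4-bis(methoxymethoxy)phenyl]-3-[4-(methoxymethoxy)-3,5-bis(3-methylbut-2-en-1-yl)phenyl]prop-2-en-1-one | COCOc1ccc(C(=O)/C=C/c2cc(CC=C(C)C)c(OCOC)c(CC=C(C)C)c2)c(OCOC)c1
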